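Readings and results were computed with made-up constants; noise was put on by code.

Percentages mislead here. By 25.0 h, counting the mean of electrophile lost and target found, Wednesday's flask shows less conversion than Friday's, 33.5% against 45.5%, yet by the same scattered readings it turned over more electrophile, 28.1 mM against 24.1 mM.

| flask | electrophile | gas | remark | time |
|---|---|---|---|---|
| Friday's | 53 mM | 18 mM (held) | run made earlier |  |
| Wednesday's | 84 mM | 18 mM (held) | run made earlier |  |
| flask | 38 mM | 18 mM (held) |  | 25 h |

| run | time / h | electrophile / % | target / % |
|---|---|---|---|
| Friday's | 2.00 | 100 | 2 |
| Friday's | 4.00 | 93 | 7 |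
| Friday's | 8.00 | 86 | 10 |
| Friday's | 12.0 | 79 | 23 |
| Friday's | 25.0 | 52 | 43 |
| Wednesday's | 5.00 | 95 | 5 |
| Wednesday's | 10.0 | 87 | 13 |
| Wednesday's | 15.0 | 81 | 18 |
| Wednesday's | 20.0 | 74 | 28 |
| Wednesday's | 25.0 | 67 | 34 |

(each reading ± 1.5 percentage points)

- at the start none of the gas is in solution
- the earlier runs do not show how much of nucleophile is bound; that part of a forecast is a guess

- part of the electrophile that has reacted at 25 h
- share of free nucleophile in free nucleophile and protonated nucleophile together, at 25 h

These two amounts can be put on an apparent saturation law, rate = V·c/(K + c), with c the electrophile concentration. Its integral is V·t = x + K·ln(c charged / c remaining), with x the amount reacted. Through the two runs, K = 20.2 mM and V = 1.46 mM/h, though two runs with scattered readings pin neither firmly.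

The decision for the new flask is whether 38 mM of electrophile can stop at 25 h or must be left longer to pass half conversion. Setting x to 0.5 of the charge gives (0.5·c charged + K·ln 2)/V = 22.7 h, the half-conversion time. This flask's value is shorter than 25 h, so the recipe stands. Continuing from that point at the rate there, this reckoning gives 54.3% reacted and nothing for the share of free nucleophile.

The forecast, from its own fit, gives 55% reacted (47% to 63%) and a share of free nucleophile of 45% (10% to 85%), noting that "The data say nothing direct about protonation".

At 25 h the flask gives 53.2% reacted and a share of free nucleophile of 27.7%, with 7.46 mM of nucleophile beside 19.5 mM of protonated nucleophile.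

    electrophile + nucleophile → acid set free + target (k = 5.49 /M/h)
    nucleophile + acid set free ⇌ protonated nucleophile, settled at all times (K = 5400 /M)
    acid set free + target → side product (k = 2.20 /M/h)
    gas ⇌ nucleophile, rate k4*(csat - [nucleophile]) (kL = 0.166 /h)
    nucleophile ⇌ dormant form (K = 0.978, k = 0.0580 /h)

In this flask, the part reacted stands 5 points lower at 22.5 h, below half conversion, and the half-conversion time of 22.7 h lies between that time and 25 h. With 95 mM of electrophile and all else held, the same reckoning gives 42.3 h, longer than 25 h, so that neighbouring flask should stand short of half conversion. It does, with 31.6% reacted and 68% of its electrophile left.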